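## Retrosynthetic overview

1. The target is read as (−)-epiafzelechin-(4β→8)-(+)-catechin. The interflavan bond C4–C8' is cut last, giving a benzylated flavan-4-yl cation (upper unit) and tetra-O-benzyl-(+)-catechin, which supplies rings D, E and F and two stereocentres.
2. Feature used: on ring A of the upper unit, O1 (on C8a) and C4 (on C4a) sit on adjacent carbons, and C4a is flanked on its other side by the oxygenated C5. This pattern results when an oxygen nucleophile and a carbon electrophile add across the triple bond of 3,5-dibenzyloxybenzyne.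
3. Ring C is therefore opened at O1–C8a and C4–C4a. This gives the aryne (ring A) and a three-carbon syn aldol aldehyde C2–C3–C4 that carries ring B, O1 and O3.
4. C2 and C3 come from an Evans syn glycolate aldol. C4 is set in the interflavan coupling, trans to O3.
5. Ring order: rings A and B are bought, ring C closes in the aryne step, the lower unit is attached, and eight benzyl ethers are removed in one hydrogenolysis.

Key step: step 9

Remark: fluoride does not deprotonate an aliphatic alcohol and would leave HF beside the aryl anion, so the aldol aldehyde enters the key step as its O-trimethylsilyl ether, from which the same fluoride frees the alkoxide under proton-free conditions.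

## Route

Step 1
Reactants: 1 (S)-4-benzyloxazolidin-2-one; 2 benzyloxyacetyl chloride
Product: 4 (S)-4-benzyl-3-(2-benzyloxyacetyl)oxazolidin-2-one, via N-lithio oxazolidinone 3 (not isolated)
Conditions: n-BuLi, THF, −78 °C; then 2, −78 → 0 °C
Reagents that add atoms: none
Why: N-Acylation of a lithiated Evans oxazolidinone by an acid chloride is routine and does not touch the auxiliary stereocentre.

Step 2
Reactants: 4 (S)-4-benzyl-3-(2-benzyloxyacetyl)oxazolidin-2-one; 5 4-benzyloxybenzaldehyde
Product: 7 (S)-4-benzyl-3-[(2S,3R)-2-benzyloxy-3-(4-benzyloxyphenyl)-3-hydroxypropanoyl]oxazolidin-2-one, via Z-dibutylboron enolate 6 (not isolated)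
Conditions: n-Bu2BOSO2CF3, Et3N, CH2Cl2, −78 → 0 °C; 5, −78 → 0 °C; then H2O2, MeOH, pH 7 buffer, 0 °C
Reagents that add atoms: none
Why: Evans syn glycolate aldol: soft enolisation gives Z-enolate 6, which reacts through a Zimmerman–Traxler chair on the enolate face away from the auxiliary benzyl group, so that the 2S,3R syn adduct (future C3 and C2 of ring C) should form.

Step 3
Reactants: 7 syn aldol imide
Product: 8 (2S,3R)-2-benzyloxy-3-(4-benzyloxyphenyl)-3-hydroxy-N-methoxy-N-methylpropanamide
Conditions: MeNH(OMe)·HCl, AlMe3, THF, −10 → 0 °C; aq potassium sodium tartrate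
Reagents that add atoms: N,O-dimethylhydroxylamine hydrochloride, CNOC.Cl
Why: Weinreb transamidation of an Evans aldol imide with the aluminium amide made from AlMe3 is directed to the exocyclic carbonyl by the aluminium alkoxide of the free hydroxyl and leaves both stereocentres alone.

Step 4
Reactants: 8 Weinreb amide
Product: 9 (2S,3R)-2-benzyloxy-3-(4-benzyloxyphenyl)-3-hydroxypropanal
Conditions: i-Bu2AlH (2.5 equiv), THF, −78 °C; aq potassium sodium tartrate, 0 °C; used without storage
Reagents that add atoms: none
Why: Weinreb amide reduction: after the first equivalent of hydride has been spent on the hydroxyl, i-Bu2AlH adds once and the chelated tetrahedral adduct holds until the cold neutral work-up, so that neither over-reduction nor epimerisation at the α-alkoxy carbon is expected.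

Step 5
Reactants: 9 hydroxy aldehyde
Product: 10 (2S,3R)-2-benzyloxy-3-(4-benzyloxyphenyl)-3-(trimethylsilyloxy)propanal
Conditions: 1-(trimethylsilyl)imidazole, CH2Cl2, 0 °C; filtration through a short silica pad to remove imidazole
Reagents that add atoms: 1-(trimethylsilyl)imidazole, C[Si](C)(C)n1ccnc1
Why: Silylation of a secondary alcohol with a silylimidazole needs no added base or acid, so the sensitive aldol aldehyde should be capped without epimerisation, retro-aldol cleavage or dehydration.

Step 6
Reactants: 11 3,5-dibenzyloxyphenol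
Product: 12 2-bromo-3,5-bis(benzyloxy)phenol
Conditions: NBS (1.0 equiv), CH2Cl2, −78 → −20 °C
Reagents that add atoms: N-bromosuccinimide, O=C1CCC(=O)N1Br
Why: Electrophilic aromatic bromination of a phenol with NBS: the two equivalent positions ortho to the hydroxyl are as activated as C4 but less crowded than that site between two benzyloxy groups, so one equivalent in the cold should give the 2-bromide.

Step 7
Reactants: 12 2-bromo-3,5-bis(benzyloxy)phenol
Product: 13 [2-bromo-3,5-bis(benzyloxy)phenoxy]trimethylsilane
Conditions: (Me3Si)2NH, THF, 70 °C; evaporation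
Reagents that add atoms: hexamethyldisilazane, C[Si](C)(C)N[Si](C)(C)C
Why: O-Silylation of a phenol with hexamethyldisilazane gives only ammonia as by-product, so that the crude silyl ether can be used after evaporation.

Step 8
Reactants: 13 aryl silyl ether
Product: 16 3,5-bis(benzyloxy)-2-(trimethylsilyl)phenyl triflate, via aryllithium 14 (not isolated), via lithium phenoxide 15 (not isolated)
Conditions: n-BuLi, THF, −78 °C; then (CF3SO2)2O, −78 °C
Reagents that add atoms: triflic anhydride, O=S(=O)(OS(=O)(=O)C(F)(F)F)C(F)(F)F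
Why: Bromine–lithium exchange, 1,3 oxygen-to-carbon silyl shift (retro-Brook rearrangement) and triflation of the phenoxide form the standard sequence to Kobayashi-type o-silylaryl triflates, and the exchange at −78 °C is faster than any attack of n-BuLi on the benzyl ethers.

Step 9
Reactants: 10 silyl-protected aldol aldehyde; 16 3,5-bis(benzyloxy)-2-(trimethylsilyl)phenyl triflate
Product: 21 (2R,3R,4RS)-3,5,7-tris(benzyloxy)-2-[4-(benzyloxy)phenyl]chroman-4-ol, via 3,5-bis(benzyloxy)benzyne 17 (not isolated), via potassium aldolate 18 (not isolated), via C4a aryl anion 19 (not isolated), via potassium C4 alkoxide 20 (not isolated)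
Conditions: 16 (1.5 equiv), dried KF (2.5 equiv), 18-crown-6, THF, −20 °C, slow addition of 10, then 0 °C; AcOH quench
Reagents that add atoms: none
Why: Proposed new method: fluoride removes the O–SiMe3 group of 10 to free aldolate 18 and the C–SiMe3 group of 16 to release, with loss of triflate, aryne 17; 18 adds through oxygen to the aryne carbon that becomes C8a, the aryl anion 19 (charge on C4a) attacks the aldehyde carbon C4, and alkoxide 20 is protonated at the quench. The closest known reaction types are the annulation of arynes with salicylaldehydes and salicylates (aryloxide addition, then closure of the aryl anion on the carbonyl group to xanthenols and xanthones) and the three-component aryne couplings in which such an aryl anion is caught by an aldehyde, whereas an aliphatic β-oxido aldehyde has not been used in this way. Ring C closes in the 6-exo-trig mode on C=O, an intramolecular step that should outrun intermolecular proton transfer to the aryl anion. C2 and C3 are carried over unchanged from the aldol, and the only new stereocentre, C4, is left uncontrolled because it becomes planar in step 11. The regioselectivity needed (O at C8a, C at C4a) is secured by the benzyloxy group beside the triple bond, which distorts the aryne so that nucleophiles attack the remote carbon and the charge develops next to the inductively withdrawing C5 oxygen. The chemoselectivity needed (aryne capture ahead of retro-aldol cleavage, enolisation and protonation) is addressed by the absence of any O–H or HF, by the low temperature and slow addition of 10, and by the excess of 16, which an idle alkoxide can attack at silicon to regenerate a silyl ether and one more aryne, so that the free alkoxide stays scarce.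

Step 10
Reactants: 22 (+)-catechin
Product: 23 5,7,3',4'-tetra-O-benzyl-(+)-catechin
Conditions: BnBr (4.4 equiv), K2CO3, DMF, 0 °C → rt, argon
Reagents that add atoms: benzyl bromide, BrCc1ccccc1
Why: Williamson etherification: K2CO3 deprotonates only the four phenols, so the secondary C3 hydroxyl stays free, and the mild temperature avoids epimerisation at C2.

Step 11
Reactants: 21 benzylated flavan-3,4-diol (both C4 epimers); 23 tetra-O-benzyl-(+)-catechin
Product: 25 3,5,7,4'-tetra-O-benzylepiafzelechin-(4β→8)-5,7,3',4'-tetra-O-benzylcatechin, via flavan-4-yl cation 24 (not isolated)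
Conditions: 23 (4 equiv, excess recovered), Me3SiOSO2CF3 (0.2 equiv), 4 Å molecular sieves, CH2Cl2, −78 → −40 °C; Et3N quench
Reagents that add atoms: none
Why: Acid-promoted flavan-4-yl cation condensation (Friedel–Crafts alkylation, the standard interflavan coupling of benzylated flavan-3,4-diol derivatives): both C4 epimers of 21 ionise to the same cation 24, which is attacked by C8, the most nucleophilic carbon of 23, on the face opposite to the cis-disposed 3-benzyloxy and 2-aryl groups, setting C4 as R (3,4-trans, 4β), while the excess of 23 suppresses self-condensation.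

Step 12
Reactants: 25 octa-O-benzyl dimer
Product: 26 gambiriin C
Conditions: H2 (1 atm), Pd(OH)2 on carbon, THF/MeOH/H2O, rt
Reagents that add atoms: none
Why: Hydrogenolysis of all eight benzyl ethers over Pd(OH)2 on carbon under neutral conditions is the usual last step for benzylated proanthocyanidins and leaves the ring C–O bonds, the interflavan bond and all five stereocentres intact.

## Compound list

1 | (S)-4-benzyloxazolidin-2-one | O=C1N[C@@H](Cc2ccccc2)CO1 | starting material
2 | benzyloxyacetyl chloride | O=C(Cl)COCc1ccccc1 | starting material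
3 | N-lithio-(S)-4-benzyloxazolidin-2-one (not isolated) | [Li]N1C(=O)OC[C@@H]1Cc1ccccc1 | intermediate
4 | (S)-4-benzyl-3-(2-benzyloxyacetyl)oxazolidin-2-one | O=C(COCc1ccccc1)N1C(=O)OC[C@@H]1Cc1ccccc1 | intermediate
5 | 4-benzyloxybenzaldehyde | O=Cc1ccc(OCc2ccccc2)cc1 | starting material
6 | Z-dibutylboron enolate of 4 (not isolated) | CCCCB(CCCC)O/C(=C\OCc1ccccc1)N1C(=O)OC[C@@H]1Cc1ccccc1 | intermediate
7 | (S)-4-benzyl-3-[(2S,3R)-2-benzyloxy-3-(4-benzyloxyphenyl)-3-hydroxypropanoyl]oxazolidin-2-one | O=C(N1C(=O)OC[C@@H]1Cc1ccccc1)[C@@H](OCc1ccccc1)[C@H](O)c1ccc(OCc2ccccc2)cc1 | intermediate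
8 | (2S,3R)-2-benzyloxy-3-(4-benzyloxyphenyl)-3-hydroxy-N-methoxy-N-methylpropanamide | CON(C)C(=O)[C@@H](OCc1ccccc1)[C@H](O)c1ccc(OCc2ccccc2)cc1 | intermediate
9 | (2S,3R)-2-benzyloxy-3-(4-benzyloxyphenyl)-3-hydroxypropanal | O=C[C@@H](OCc1ccccc1)[C@H](O)c1ccc(OCc2ccccc2)cc1 | intermediate
10 | (2S,3R)-2-benzyloxy-3-(4-benzyloxyphenyl)-3-(trimethylsilyloxy)propanal | O=C[C@@H](OCc1ccccc1)[C@H](O[Si](C)(C)C)c1ccc(OCc2ccccc2)cc1 | intermediate
11 | 3,5-dibenzyloxyphenol | Oc1cc(OCc2ccccc2)cc(OCc2ccccc2)c1 | starting material
12 | 2-bromo-3,5-bis(benzyloxy)phenol | Oc1cc(OCc2ccccc2)cc(OCc2ccccc2)c1Br | intermediate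
13 | [2-bromo-3,5-bis(benzyloxy)phenoxy]trimethylsilane | C[Si](C)(C)Oc1cc(OCc2ccccc2)cc(OCc2ccccc2)c1Br | intermediate
14 | 2,4-bis(benzyloxy)-6-(trimethylsilyloxy)phenyllithium (not isolated) | C[Si](C)(C)Oc1cc(OCc2ccccc2)cc(OCc2ccccc2)c1[Li] | intermediate
15 | lithium 3,5-bis(benzyloxy)-2-(trimethylsilyl)phenoxide (not isolated) | [Li+].[O-]c1cc(OCc2ccccc2)cc(OCc2ccccc2)c1[Si](C)(C)C | intermediate
16 | 3,5-bis(benzyloxy)-2-(trimethylsilyl)phenyl triflate | C[Si](C)(C)c1c(OS(=O)(=O)C(F)(F)F)cc(OCc2ccccc2)cc1OCc1ccccc1 | intermediate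
17 | 3,5-bis(benzyloxy)benzyne (not isolated) | C1#CC(OCc2ccccc2)=CC(OCc2ccccc2)=C1 | intermediate
18 | potassium alkoxide of aldehyde 9 (not isolated) | O=C[C@@H](OCc1ccccc1)[C@H]([O-])c1ccc(OCc2ccccc2)cc1.[K+] | intermediate
19 | aryl ether aldehyde with carbanion at C4a, potassium salt (not isolated) | O=C[C@@H](OCc1ccccc1)[C@H](Oc1cc(OCc2ccccc2)cc(OCc2ccccc2)[c-]1)c1ccc(OCc2ccccc2)cc1.[K+] | intermediate
20 | potassium C4 alkoxide of 21 (not isolated) | c5ccccc5COc1ccc([C@H]2Oc3cc(OCc5ccccc5)cc(OCc5ccccc5)c3C([O-])[C@H]2OCc5ccccc5)cc1.[K+] | intermediate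
21 | (2R,3R,4RS)-3,5,7-tris(benzyloxy)-2-[4-(benzyloxy)phenyl]chroman-4-ol (3,5,7,4'-tetra-O-benzyl-2,3-cis-flavan-3,4-diol, both C4 epimers) | c5ccccc5COc1ccc([C@H]2Oc3cc(OCc5ccccc5)cc(OCc5ccccc5)c3C(O)[C@H]2OCc5ccccc5)cc1 | intermediate
22 | (+)-catechin | O[C@H]1Cc2c(O)cc(O)cc2O[C@@H]1c1ccc(O)c(O)c1 | starting material
23 | 5,7,3',4'-tetra-O-benzyl-(+)-catechin | O[C@H]1Cc2c(OCc3ccccc3)cc(OCc3ccccc3)cc2O[C@@H]1c1ccc(OCc2ccccc2)c(OCc2ccccc2)c1 | intermediate
24 | (2R,3R)-tetra-O-benzylflavan-4-yl cation, triflate (not isolated) | c5ccccc5COc1ccc([C@H]2Oc3cc(OCc5ccccc5)cc(OCc5ccccc5)c3[CH+][C@H]2OCc5ccccc5)cc1.[O-]S(=O)(=O)C(F)(F)F | intermediate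
25 | octa-O-benzyl gambiriin C (upper unit 2R,3R,4R; lower unit 2R,3S, free 3-OH) | c9ccccc9COc1ccc([C@H]2Oc3cc(OCc9ccccc9)cc(OCc9ccccc9)c3[C@H](c3c(OCc9ccccc9)cc(OCc9ccccc9)c4c3O[C@H](c3ccc(OCc9ccccc9)c(OCc9ccccc9)c3)[C@@H](O)C4)[C@H]2OCc9ccccc9)cc1 | intermediate
26 | gambiriin C, (−)-epiafzelechin-(4β→8)-(+)-catechin | Oc1ccc([C@H]2Oc3cc(O)cc(O)c3[C@H](c3c(O)cc(O)c4c3O[C@H](c3ccc(O)c(O)c3)[C@@H](O)C4)[C@H]2O)cc1 | target

## Step count and risks

Total step count: 12. Longest linear sequence: 8 (steps 1, 2, 3, 4, 5, 9, 11, 12).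

**Step 9.** Four processes may defeat it:
- retro-aldol cleavage or enolisation of the free alkoxide (the latter with epimerisation at C3) before it meets the aryne;
- protonation of the aryl anion before ring closure;
- attack of the aldehyde oxygen on the aryne;
- arylation of the product alkoxide by a second aryne.

The fallback sets out from 10 and returns at 21. It makes the same two bonds one after the other, in reverse order, by known reactions. 1,3,5-Trifluorobenzene and two equivalents of sodium benzyl oxide (NaH, BnOH, DMF) give 1,3-bis(benzyloxy)-5-fluorobenzene F1. n-BuLi (THF, −78 °C) lithiates it between fluorine and a benzyloxy group (directed ortho-metalation) to give 2,4-bis(benzyloxy)-6-fluorophenyllithium F2. F2 is stable to loss of LiF at this temperature. It adds to aldehyde 10 and forms C4–C4a, giving the silyl-protected fluoroaryl carbinol F3. K2CO3 in MeOH removes the silyl group and leaves the fluoroaryl 1,3-diol F4. One equivalent of KH (THF/DMF, warming) then closes O1–C8a by intramolecular SNAr displacement of fluoride, a pyran closure known for epi-series flavans. Only the C2 oxygen can reach the C–F carbon through a six-membered ring, so the C4 hydroxyl needs no protection, and 21 results.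

**Step 11.** The cation may be consumed by ring A of a second upper unit (oligomerisation). The nucleophile may also react through C6 or through its free hydroxyl.

The fallback sets out from 21 and returns at 26. It uses a bromine cap. NBS (CH2Cl2, −78 °C) brominates ring A of 21 at C8 to give the 8-bromo flavan-3,4-diol derivative F5, whose ring A can no longer act as a nucleophile. Coupling with a near-equimolar amount of 23 (BF3·OEt2 or Me3SiOSO2CF3, CH2Cl2, −78 °C) gives the 8-bromo octa-O-benzyl dimer F6. Hydrogenolysis (H2, Pd(OH)2 on carbon, Et3N, THF/MeOH/H2O) removes the bromine together with the eight benzyl groups and gives 26.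

**Step 4.** The free α-alkoxy-β-hydroxy aldehyde may epimerise, cleave by retro-aldol reaction, dehydrate or self-associate during work-up and handling.

The fallback sets out from 8 and returns at 10, and the free aldehyde is never handled. 1-(Trimethylsilyl)imidazole (CH2Cl2, 0 °C) converts 8 into the O-trimethylsilyl Weinreb amide F7. One equivalent of i-Bu2AlH (toluene, −78 °C, pH 7 buffered work-up) then reduces F7 directly to 10.

## Further compounds

F1 | step 9 | 1,3-bis(benzyloxy)-5-fluorobenzene | Fc1cc(OCc2ccccc2)cc(OCc2ccccc2)c1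
F2 | step 9 | 2,4-bis(benzyloxy)-6-fluorophenyllithium | [Li]c1c(F)cc(OCc2ccccc2)cc1OCc1ccccc1
F3 | step 9 | 1-[2,4-bis(benzyloxy)-6-fluorophenyl]-2-benzyloxy-3-(4-benzyloxyphenyl)-3-(trimethylsilyloxy)propan-1-ol (C1 epimers; C2 and C3 as in 10) | OC(c1c(F)cc(OCc2ccccc2)cc1OCc1ccccc1)[C@@H](OCc1ccccc1)[C@H](O[Si](C)(C)C)c1ccc(OCc2ccccc2)cc1
F4 | step 9 | 1-[2,4-bis(benzyloxy)-6-fluorophenyl]-2-benzyloxy-3-(4-benzyloxyphenyl)propane-1,3-diol (C1 epimers; C2 and C3 as in 9) | OC(c1c(F)cc(OCc2ccccc2)cc1OCc1ccccc1)[C@@H](OCc1ccccc1)[C@H](O)c1ccc(OCc2ccccc2)cc1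
F5 | step 11 | 8-bromo derivative of 21 (both C4 epimers) | c5ccccc5COc1ccc([C@H]2Oc3c(Br)c(OCc5ccccc5)cc(OCc5ccccc5)c3C(O)[C@H]2OCc5ccccc5)cc1
F6 | step 11 | 8-bromo derivative of 25 (bromine on ring A of the upper unit) | c9ccccc9COc1ccc([C@H]2Oc3c(Br)c(OCc9ccccc9)cc(OCc9ccccc9)c3[C@H](c3c(OCc9ccccc9)cc(OCc9ccccc9)c4c3O[C@H](c3ccc(OCc9ccccc9)c(OCc9ccccc9)c3)[C@@H](O)C4)[C@H]2OCc9ccccc9)cc1
F7 | step 4 | (2S,3R)-2-benzyloxy-3-(4-benzyloxyphenyl)-N-methoxy-N-methyl-3-(trimethylsilyloxy)propanamide | CON(C)C(=O)[C@@H](OCc1ccccc1)[C@H](O[Si](C)(C)C)c1ccc(OCc2ccccc2)cc1
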